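I am asked how the J in this flask divides between X and Q, early and at the end.

| flask | J | Z | remark | time |
|---|---|---|---|---|
| Saturday's | 0.10 M | 0.050 M | run made earlier |  |
| Monday's | 0.10 M | 0.20 M | run made earlier |  |
| Wednesday's | 0.050 M | 0.10 M | run made earlier |  |
| flask | 0.10 M | 0.100 M |  | 3.0 h |

| run | time / h | X / % | Q / % |
|---|---|---|---|
| Saturday's | 0.200 | 7 | 16 |
| Saturday's | 0.333 | 11 | 33 |
| Saturday's | 0.500 | 24 | 43 |
| Saturday's | 0.833 | 36 | 51 |
| Saturday's | 1.33 | 44 | 50 |
| Saturday's | 2.50 | 47 | 53 |
| Monday's | 0.200 | 1 | 27 |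
| Monday's | 0.333 | 1 | 63 |
| Monday's | 0.500 | 4 | 84 |
| Monday's | 0.833 | 3 | 99 |
| Monday's | 1.33 | 4 | 98 |
| Monday's | 2.50 | 3 | 96 |
| Wednesday's | 0.500 | 5 | 88 |
| Wednesday's | 1.00 | 5 | 94 |
| Wednesday's | 1.33 | 6 | 93 |
| Wednesday's | 2.00 | 6 | 93 |
| Wednesday's | 2.50 | 6 | 95 |

(readings scatter by 1.5 percentage points)

1. share of X in X plus Q at 6.0 min
2. share of X in X plus Q at 3.0 h
3. which of X and Q there is more of at 3.0 h

- as a solid, counted per litre of solution: J
- on the list of suspects stand: L -> Q; D -> X; Z -> G; J <-> D; D + Z -> L; D + Z <-> E
- at the start none of J is in solution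

I take it that J dissolves to D, and that D goes either to X by itself or with Z to L and on to Q. X then forms against L in the ratio K/[Z], with K a selectivity factor. Since Z consumed equals Q, X = K ln(charged [Z]/remaining [Z]). Monday's end gives 0.00459 M and Wednesday's 0.00466 M, though from X readings near 6% with a scatter of 1.5 percentage points.

My number is φ, K over the charged [Z], the X made per L made at the first moment: for this flask 0.0462. The ratio drifts upward as Z is used. J and Z are charged equally here, so the Z left at the end equals the X made, and the X share y obeys y = −φ ln y. That gives 10.4% at 3.0 h, with Q ahead. I take this flask as finished by then, as Monday's readings stand still within their scatter from 0.833 h.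

Early, one number is not enough. On Saturday's charge φ starts the share at 8.46%, yet the reading at 0.200 h gives 30.4%, which I read as Q waiting behind L. So at 6.0 min I expect this flask above its starting 4.42%, and φ gives me no figure.

The forecast says 20% (10% to 35%) early, on the ground that “Q lags behind its formation”, and 12% (9% to 16%) at the end with the reaction finished, higher than my end figure, with Q ahead.

The flask gives 18.1% at 6.0 min and 11.2% at 3.0 h, with 88.8% Q against 11.2% X.

    L → Q (k = 0.120 /min)
    D → X (k = 0.0350 /min)
    Z → G (k = 1.80 × 10⁻⁵ /min)
    J ⇌ D, rate k4*(cs4 - [D]) while solid is left; crystals form when [D] > cs4 (solubility = 0.0840 M, k = 0.0720 /min)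
    D + Z → L (k = 7.20 /M/min)
    D + Z ⇌ E (K = 4.50 /M, k = 1.80 /M/min)

The neighbouring flask holds 0.060 M of Z, 0.600 equiv, so its φ is 0.0770. The balance changes there: the Z left at the end is X minus the excess of J over Z. The same integral then gives an X share of 40.0%. That neighbouring flask ends with 40.0% X and 60.0% Q, and Z, its limiting reagent, stands at 0.059% of its charge.

The data were generated by integration on assumed constants; noise was put on by code.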